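**Retrosynthetic overview**

1. The two amide N–acyl bonds are cut last, to two bought pyrrole acyl donors. Before that, both 2-aminoimidazoles are traced back to two acetyl groups on C1 and C4 of an all-trans cyclobutane (α-chlorination, amination, cyanamide condensation).
2. The C4 acetyl comes from conjugate addition of a masked acetyl anion to a C1-acetylcyclobutene (C1=C4). That enone comes from a C1 cyclobutanone through its C1–C4 enol triflate and a carbonylative methyl coupling.
3. The strategy rests on the cyclobutane C1–C4 (numbered as in the target SMILES): C2 and C3 with their one-carbon nitrogen arms are a trans-1,2-dicarboxylate, that is a fumarate, and C1–C4 is a two-carbon unit that a ketene acetal supplies, C1 arriving as the acetal (masked ketone) carbon. The C3–C4 and C1–C2 bonds are therefore disconnected to di-(−)-menthyl fumarate and 1,1-dimethoxyethene.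
4. Ring order: the cyclobutane first (step 2), then both imidazoles together (step 15); the pyrroles are bought.
5. The all-trans core has a twofold axis, so the two arms are homotopic at the diacetyl stage and are told apart there by mono-reduction of a diazide.

Key step: step 2

Assumption: di-(−)-menthyl fumarate is taken to deliver the (1S,2R) cycloadduct, the hand that maps onto C2 and C3 of the target; should the opposite hand form, (+)-menthol would be used with nothing else changed.

**Route**

Step 1
Reactants: 1 fumaryl chloride; 2 (−)-menthol (two equivalents, one for each acyl chloride)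
Product: 3 di-(−)-menthyl fumarate
Conditions: 2 (2.1 equiv), pyridine, DMAP (cat.), CH2Cl2, 0 to 23 °C
Reagents that add atoms: (−)-menthol (second equivalent of 2), CC(C)[C@@H]1CC[C@@H](C)C[C@H]1O
Why: Each acyl chloride of 1 acylates one molecule of the secondary alcohol under nucleophilic (DMAP) catalysis, so two equivalents of 2 are consumed per fumaryl chloride and the diester should form without touching the E alkene or the menthyl stereocentres.

Step 2
Reactants: 3 di-(−)-menthyl fumarate; 4 1,1-dimethoxyethene
Product: 6 di-(−)-menthyl (1S,2R)-3,3-dimethoxycyclobutane-1,2-dicarboxylate, via zwitterion 5 (not isolated)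
Conditions: Et2AlCl (2 equiv), toluene/hexane, −78 °C; then aqueous NaHCO3
Reagents that add atoms: none
Why: Et2AlCl binds the ester carbonyls and lowers the fumarate LUMO, the nucleophilic CH2 of 4 (target C4) adds in Michael fashion to one alkene carbon (target C3) to give zwitterion 5, an aluminium ester enolate tethered to a dimethoxycarbenium ion, and the enolate carbon (C2) then attacks the carbenium carbon (C1). The closest known reaction type is the Lewis acid promoted stepwise [2+2] cycloaddition of ketene acetals and related electron-rich alkenes with fumarates and acrylates. The cyclobutane closes by a 4-exo-trig attack of the enolate on the oxocarbenium carbon, which at −78 °C should be faster than rotation about the C2–C3 bond. C3 is set in the conjugate addition by the menthyl auxiliaries, whose isopropyl groups in the s-trans ester–aluminium complexes cover the same alkene face at both carbons, and C2 is set on ring closure trans to C3 by the retained E geometry, which is also the more stable arrangement. The step needs facial and trans selectivity: the first is secured by two matched auxiliaries on a twofold-symmetric fumarate (attack at either alkene carbon from the open face gives the same product), the second by fast collapse of the ion pair.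

Step 3
Reactants: 6 di-(−)-menthyl (1S,2R)-3,3-dimethoxycyclobutane-1,2-dicarboxylate
Product: 7 [(1S,2S)-3,3-dimethoxycyclobutane-1,2-diyl]dimethanol
Conditions: LiAlH4, THF, 0 to 23 °C; then H2O, aqueous NaOH
Reagents that add atoms: none
Why: Hydride reduction of both esters (LiAlH4 ester reduction) leaves the acetal and the two ring stereocentres untouched and releases the auxiliary as recoverable menthol.

Step 4
Reactants: 7 [(1S,2S)-3,3-dimethoxycyclobutane-1,2-diyl]dimethanol
Product: 8 (1S,2S)-1,2-bis[(benzyloxy)methyl]-3,3-dimethoxycyclobutane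
Conditions: NaH, BnBr, Bu4NI (cat.), THF/DMF, 0 to 23 °C
Reagents that add atoms: benzyl bromide, BrCc1ccccc1
Why: Williamson etherification of both primary alkoxides installs benzyl ethers, which are inert to the enolate, palladium and cuprate chemistry that follows and come off later without affecting ketones.

Step 5
Reactants: 8 (1S,2S)-1,2-bis[(benzyloxy)methyl]-3,3-dimethoxycyclobutane
Product: 9 (2S,3S)-2,3-bis[(benzyloxy)methyl]cyclobutan-1-one
Conditions: 0.5 M H2SO4, MeCN, 23 °C
Reagents that add atoms: water, O
Why: Acid-catalysed acetal hydrolysis unmasks the C1 ketone; C2 becomes α to the carbonyl, but any enolisation should return the more stable 2,3-trans isomer because C3 is fixed.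

Step 6
Reactants: 9 (2S,3S)-2,3-bis[(benzyloxy)methyl]cyclobutan-1-one
Product: 10 (3S,4S)-3,4-bis[(benzyloxy)methyl]cyclobut-1-en-1-yl trifluoromethanesulfonate
Conditions: KN(SiMe3)2 added to 9 and PhNTf2, THF, −78 °C
Reagents that add atoms: N-phenylbis(trifluoromethanesulfonimide), O=S(=O)(N(c1ccccc1)S(=O)(=O)C(F)(F)F)C(F)(F)F
Why: Kinetic deprotonation by the hindered amide base should occur at the unsubstituted C4 methylene and not at the flanked tertiary C2–H, and in-situ O-triflation of the enolate (enol triflate formation) fixes the C1=C4 double bond before aldol or β-alkoxide loss can compete.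

Step 7
Reactants: 10 (3S,4S)-3,4-bis[(benzyloxy)methyl]cyclobut-1-en-1-yl trifluoromethanesulfonate
Product: 11 1-{(3S,4R)-3,4-bis[(benzyloxy)methyl]cyclobut-1-en-1-yl}ethan-1-one
Conditions: CO (1 atm), Me4Sn, Pd(PPh3)4 (5 mol %), LiCl, THF, 55 °C
Reagents that add atoms: carbon monoxide, [C-]#[O+]; tetramethylstannane, C[Sn](C)(C)C
Why: Carbonylative Stille coupling: oxidative addition of zerovalent palladium into the C1–OTf bond, CO insertion to the acylpalladium, methyl transfer from tin and reductive elimination should give the C1 methyl ketone with the C1=C4 alkene in conjugation.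

Step 8
Reactants: 11 1-{(3S,4R)-3,4-bis[(benzyloxy)methyl]cyclobut-1-en-1-yl}ethan-1-one
Product: 14 1,1'-{(1S,2S,3R,4R)-3,4-bis[(benzyloxy)methyl]cyclobutane-1,2-diyl}di(ethan-1-one) (all-trans), via lithium enolate 12 (not isolated), via C1-epimeric diketone 13 (not isolated)
Conditions: [CH2=C(OEt)]2CuLi (from ethyl vinyl ether, t-BuLi, CuI), THF, −78 to −40 °C; then 1 M HCl, THF, 23 °C; then K2CO3, MeOH, 23 °C
Reagents that add atoms: ethyl vinyl ether (as its lithiated cuprate), C=COCC; water, O
Why: Conjugate addition of an α-alkoxyvinyl cuprate (masked acetyl anion) to the strained enone should deliver the two-carbon unit to C4 anti to the C3 arm, acid hydrolyses the enol ether to the second acetyl group, and because C1 and C4 are both α to ketones the carbonate equilibration should move the kinetically protonated C1 epimer to the all-trans isomer, the most stable arrangement.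

Step 9
Reactants: 14 all-trans diacetyl bis(benzyl ether)
Product: 15 1,1'-[(1S,2S,3R,4R)-3,4-bis(hydroxymethyl)cyclobutane-1,2-diyl]di(ethan-1-one)
Conditions: H2 (1 atm), Pd(OH)2/C, EtOAc/EtOH, 23 °C
Reagents that add atoms: none
Why: Hydrogenolysis of the benzyl ethers under neutral conditions leaves the aliphatic ketones and the four ring stereocentres untouched.

Step 10
Reactants: 15 all-trans diacetyl diol
Product: 16 [(1R,2R,3S,4S)-3,4-diacetylcyclobutane-1,2-diyl]bis(methylene) dimethanesulfonate
Conditions: MsCl, Et3N, CH2Cl2, 0 °C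
Reagents that add atoms: methanesulfonyl chloride, CS(=O)(=O)Cl
Why: Sulfonylation of the two primary alcohols traps the open hydroxy ketone form and is much faster than any reaction at the ketone α-positions.

Step 11
Reactants: 16 all-trans diacetyl dimesylate
Product: 17 1,1'-[(1S,2S,3R,4R)-3,4-bis(azidomethyl)cyclobutane-1,2-diyl]di(ethan-1-one)
Conditions: NaN3, DMF, 50 °C
Reagents that add atoms: sodium azide, [Na+].[N-]=[N+]=[N-]
Why: SN2 displacement of the primary mesylates by the weakly basic azide ion should not disturb the epimerisable centres, which in any case sit in their stable all-trans arrangement.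

Step 12
Reactants: 17 all-trans diacetyl diazide; 18 4-bromo-2-(trichloroacetyl)-1H-pyrrole
Product: 20 N-{[all-trans-3,4-diacetyl-2-(azidomethyl)cyclobutyl]methyl}-4-bromo-1H-pyrrole-2-carboxamide, via azido ammonium chloride 19 (not isolated)
Conditions: PPh3 (1.0 equiv), Et2O/EtOAc and 1 M HCl (two phases), 0 to 23 °C; aqueous phase: NaHCO3, 18, EtOAc, 23 °C
Reagents that add atoms: none
Why: Staudinger reduction under two-phase conditions should stop after one azide because the protonated monoamine moves into the aqueous acid away from the phosphine, the twofold symmetry of 17 makes either arm give the same compound, and the liberated amine is then acylated by the trichloromethyl ketone (haloform-type acyl transfer) faster than it can condense with a ketone.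

Step 13
Reactants: 20 azido bromopyrrole amide diketone
Product: 21 N-{[all-trans-2-(azidomethyl)-3,4-bis(chloroacetyl)cyclobutyl]methyl}-4-bromo-1H-pyrrole-2-carboxamide
Conditions: BnNMe3ICl2, ClCH2CH2Cl/MeOH, 60 °C
Reagents that add atoms: benzyltrimethylammonium dichloroiodate, C[N+](C)(C)Cc1ccccc1.Cl[I-]Cl
Why: Electrophilic α-chlorination through the enol should occur at the two methyl groups, since enolisation toward the ring would place an exocyclic double bond on the cyclobutane; closely related all-trans diacetylcyclobutanes carrying bromopyrrole amides are known to behave this way with this reagent.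

Step 14
Reactants: 21 bis(chloromethyl ketone)
Product: 23 N-{[all-trans-3,4-bis(aminoacetyl)-2-(azidomethyl)cyclobutyl]methyl}-4-bromo-1H-pyrrole-2-carboxamide dihydrochloride, via bis(diformylamide) 22 (not isolated)
Conditions: NaN(CHO)2, MeCN, 35 °C; then HCl, MeOH, 23 °C
Reagents that add atoms: sodium diformylamide, [Na+].O=C[N-]C=O; hydrogen chloride, Cl
Why: Gabriel-type SN2 amination with the diformylamide anion avoids over-alkylation, and acidic methanolysis of the formyl groups gives the α-aminoketones as hydrochlorides, which cannot self-condense to dihydropyrazines.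

Step 15
Reactants: 23 bis(α-aminoketone) dihydrochloride
Product: 24 N-{[all-trans-2-(azidomethyl)-3,4-bis(2-amino-1H-imidazol-4-yl)cyclobutyl]methyl}-4-bromo-1H-pyrrole-2-carboxamide dihydrochloride
Conditions: H2NCN, H2O (pH 4.5), 95 °C
Reagents that add atoms: cyanamide, N#CN
Why: Guanylation of each α-amino group by cyanamide followed by cyclodehydration onto the adjacent ketone (the cyanamide synthesis of 2-aminoimidazoles from α-aminoketones) builds both heterocycles with the cyclobutane on C4 of each ring, and azide, amide and aryl bromide are inert to hot weakly acidic water.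

Step 16
Reactants: 24 azido bis(2-aminoimidazole) dihydrochloride
Product: 25 N-{[all-trans-2-(aminomethyl)-3,4-bis(2-amino-1H-imidazol-4-yl)cyclobutyl]methyl}-4-bromo-1H-pyrrole-2-carboxamide trihydrochloride
Conditions: PMe3, THF/H2O, 23 °C; then aqueous HCl
Reagents that add atoms: hydrogen chloride, Cl
Why: Staudinger reduction converts the remaining azide to the primary amine without the hydrogenolysis risk that a palladium reduction would pose to the aryl bromide.

Step 17
Reactants: 25 amine trihydrochloride; 26 2-(trichloroacetyl)-1H-pyrrole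
Product: 27 desbromosceptrine
Conditions: i-Pr2NEt, DMF, 23 °C; then aqueous NaHCO3, reversed-phase chromatography
Reagents that add atoms: none
Why: Acyl transfer from the trichloromethyl ketone should be selective for the primary alkylamine, because the 2-aminoimidazoles are delocalised amidine-type nitrogens of low nucleophilicity, as in acylations of other 2-aminoimidazole alkylamines with trichloroacetylpyrroles.

**Compound list**

1 | fumaryl chloride | O=C(Cl)/C=C/C(=O)Cl | starting material
2 | (−)-menthol | CC(C)[C@@H]1CC[C@@H](C)C[C@H]1O | starting material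
3 | di-(−)-menthyl fumarate | CC(C)[C@@H]1CC[C@@H](C)C[C@H]1OC(=O)/C=C/C(=O)O[C@@H]1C[C@H](C)CC[C@H]1C(C)C | intermediate
4 | 1,1-dimethoxyethene | C=C(OC)OC | starting material
5 | zwitterion after C3–C4 bond formation: aluminium ester enolate at C2, dimethoxycarbenium ion at C1 | CO[C+](OC)C[C@H](C(=O)O[C@@H]1C[C@H](C)CC[C@H]1C(C)C)/C=C(/O[Al-](CC)(CC)Cl)O[C@@H]1C[C@H](C)CC[C@H]1C(C)C | intermediate (not isolated)
6 | di-(−)-menthyl (1S,2R)-3,3-dimethoxycyclobutane-1,2-dicarboxylate (trans) | COC1(OC)C[C@H](C(=O)O[C@@H]2C[C@H](C)CC[C@H]2C(C)C)[C@H]1C(=O)O[C@@H]1C[C@H](C)CC[C@H]1C(C)C | intermediate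
7 | [(1S,2S)-3,3-dimethoxycyclobutane-1,2-diyl]dimethanol | COC1(OC)C[C@H](CO)[C@H]1CO | intermediate
8 | (1S,2S)-1,2-bis[(benzyloxy)methyl]-3,3-dimethoxycyclobutane | COC1(OC)C[C@H](COCc2ccccc2)[C@H]1COCc1ccccc1 | intermediate
9 | (2S,3S)-2,3-bis[(benzyloxy)methyl]cyclobutan-1-one | O=C1C[C@H](COCc2ccccc2)[C@H]1COCc1ccccc1 | intermediate
10 | (3S,4S)-3,4-bis[(benzyloxy)methyl]cyclobut-1-en-1-yl trifluoromethanesulfonate | O=S(=O)(OC1=C[C@H](COCc2ccccc2)[C@H]1COCc1ccccc1)C(F)(F)F | intermediate
11 | 1-{(3S,4R)-3,4-bis[(benzyloxy)methyl]cyclobut-1-en-1-yl}ethan-1-one | CC(=O)C1=C[C@H](COCc2ccccc2)[C@H]1COCc1ccccc1 | intermediate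
12 | lithium enolate of the conjugate adduct (exocyclic C1=C(OLi)CH3, 1-ethoxyvinyl on C4 trans to the C3 arm; enolate geometry drawn as from the s-trans enone, of no consequence) | [Li]O/C(C)=C1\[C@H](COCc2ccccc2)[C@@H](COCc2ccccc2)[C@@H]1C(=C)OCC | intermediate (not isolated)
13 | C1 epimer of 14 (C1 acetyl cis to the C2 arm and to the C4 acetyl) | CC(=O)[C@@H]1[C@H](COCc2ccccc2)[C@@H](COCc2ccccc2)[C@@H]1C(C)=O | intermediate (not isolated)
14 | 1,1'-{(1S,2S,3R,4R)-3,4-bis[(benzyloxy)methyl]cyclobutane-1,2-diyl}di(ethan-1-one), all-trans | CC(=O)[C@H]1[C@H](COCc2ccccc2)[C@@H](COCc2ccccc2)[C@@H]1C(C)=O | intermediate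
15 | 1,1'-[(1S,2S,3R,4R)-3,4-bis(hydroxymethyl)cyclobutane-1,2-diyl]di(ethan-1-one), all-trans | CC(=O)[C@H]1[C@H](CO)[C@@H](CO)[C@@H]1C(C)=O | intermediate
16 | [(1R,2R,3S,4S)-3,4-diacetylcyclobutane-1,2-diyl]bis(methylene) dimethanesulfonate, all-trans | CC(=O)[C@H]1[C@H](COS(C)(=O)=O)[C@@H](COS(C)(=O)=O)[C@@H]1C(C)=O | intermediate
17 | 1,1'-[(1S,2S,3R,4R)-3,4-bis(azidomethyl)cyclobutane-1,2-diyl]di(ethan-1-one), all-trans | CC(=O)[C@H]1[C@H](CN=[N+]=[N-])[C@@H](CN=[N+]=[N-])[C@@H]1C(C)=O | intermediate
18 | 4-bromo-2-(trichloroacetyl)-1H-pyrrole | O=C(c1cc(Br)c[nH]1)C(Cl)(Cl)Cl | starting material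
19 | all-trans 1,1'-[3-(aminomethyl)-4-(azidomethyl)cyclobutane-1,2-diyl]di(ethan-1-one) hydrochloride (ring configuration as in 17) | CC(=O)[C@H]1[C@H](CN=[N+]=[N-])[C@@H](CN)[C@@H]1C(C)=O.Cl | intermediate (not isolated)
20 | N-{[all-trans-3,4-diacetyl-2-(azidomethyl)cyclobutyl]methyl}-4-bromo-1H-pyrrole-2-carboxamide (ring configuration as in 17) | CC(=O)[C@H]1[C@H](CN=[N+]=[N-])[C@@H](CNC(=O)c2cc(Br)c[nH]2)[C@@H]1C(C)=O | intermediate
21 | N-{[all-trans-2-(azidomethyl)-3,4-bis(chloroacetyl)cyclobutyl]methyl}-4-bromo-1H-pyrrole-2-carboxamide | O=C(CCl)[C@H]1[C@H](CN=[N+]=[N-])[C@@H](CNC(=O)c2cc(Br)c[nH]2)[C@@H]1C(=O)CCl | intermediate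
22 | N-{[all-trans-2-(azidomethyl)-3,4-bis(N,N-diformylglycyl)cyclobutyl]methyl}-4-bromo-1H-pyrrole-2-carboxamide | O=CN(C=O)CC(=O)[C@H]1[C@H](CN=[N+]=[N-])[C@@H](CNC(=O)c2cc(Br)c[nH]2)[C@@H]1C(=O)CN(C=O)C=O | intermediate (not isolated)
23 | N-{[all-trans-3,4-bis(aminoacetyl)-2-(azidomethyl)cyclobutyl]methyl}-4-bromo-1H-pyrrole-2-carboxamide dihydrochloride | NCC(=O)[C@H]1[C@H](CN=[N+]=[N-])[C@@H](CNC(=O)c2cc(Br)c[nH]2)[C@@H]1C(=O)CN.Cl.Cl | intermediate
24 | N-{[all-trans-2-(azidomethyl)-3,4-bis(2-amino-1H-imidazol-4-yl)cyclobutyl]methyl}-4-bromo-1H-pyrrole-2-carboxamide dihydrochloride | Nc1ncc([C@H]2[C@H](CN=[N+]=[N-])[C@@H](CNC(=O)c3cc(Br)c[nH]3)[C@@H]2c2cnc(N)[nH]2)[nH]1.Cl.Cl | intermediate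
25 | N-{[all-trans-2-(aminomethyl)-3,4-bis(2-amino-1H-imidazol-4-yl)cyclobutyl]methyl}-4-bromo-1H-pyrrole-2-carboxamide trihydrochloride | Nc1ncc([C@H]2[C@H](CN)[C@@H](CNC(=O)c3cc(Br)c[nH]3)[C@@H]2c2cnc(N)[nH]2)[nH]1.Cl.Cl.Cl | intermediate
26 | 2-(trichloroacetyl)-1H-pyrrole | O=C(c1ccc[nH]1)C(Cl)(Cl)Cl | starting material
27 | desbromosceptrine (free base) | Nc1ncc([C@H]2[C@H](CNC(=O)c3ccc[nH]3)[C@@H](CNC(=O)c3cc(Br)c[nH]3)[C@@H]2c2cnc(N)[nH]2)[nH]1 | target

**Step count and risks**

Total step count: 17. Longest linear sequence: 17 steps (fumaryl chloride to the target; the two pyrrole acyl donors are bought).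

Steps most likely to fail:

1. Step 12. The two azides are homotopic, so selectivity for reducing only one depends on the monoamine being pulled into the acid phase. If the aminophosphonium intermediate stays in the organic layer, over-reduction to the diamine or incomplete conversion would erode the yield, and the transient amino ketone could also condense internally before it is acylated.
   Fallback: the route sets out from 15 and places the two nitrogens one at a time. Monosulfonylation of the symmetric diol (TsCl, Ag2O, KI cat., CH2Cl2) should give the monotosylate F1 as a single compound. NaN3 in DMF would then give the azido alcohol F2, MsCl/Et3N the azido mesylate F3, and KN(CO2t-Bu)2 in DMF the azido bis(tert-butoxycarbonyl)imide F4. HCl in dioxane removes both carbamates and comes back to the route at 19, which is acylated with 18 as in the second half of step 12.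

2. Step 8. The alkoxyvinyl cuprate may decompose before it adds, may attack the carbonyl directly, or may trigger oligomerisation or ring opening of the strained enone; the base equilibration could also be slowed by the reluctance of the ring carbons to enolise.
   Fallback: from 11, Michael addition of nitroethane (DBU cat., MeCN, 23 °C) should give the nitro ketone F5 (mixture at the nitro-bearing carbon, ring centres equilibrated trans). A Nef reaction (NaOMe, MeOH; then cold aqueous H2SO4), followed by the same K2CO3/MeOH equilibration, converts the nitroalkyl group into the second acetyl group and comes back to the route at 14.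

3. Step 7. Methyl transfer from tin is slow, so direct coupling without CO insertion or thermal decay of the cyclobutenyl triflate may compete with the desired acyl transfer.
   Fallback: from 10, a non-carbonylative Stille coupling with tributyl(1-ethoxyvinyl)stannane (Pd(PPh3)4, LiCl, THF, 60 °C) forms the C1–acyl carbon bond directly and should give the ethoxydiene F6. Mild hydrolysis (1 M HCl, THF, 23 °C) comes back to the route at 11.

**Further compounds**

F1 | step 12 | all-trans 1,1'-[3-(hydroxymethyl)-4-(tosyloxymethyl)cyclobutane-1,2-diyl]di(ethan-1-one) | CC(=O)[C@H]1[C@H](COS(=O)(=O)c2ccc(C)cc2)[C@@H](CO)[C@@H]1C(C)=O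
F2 | step 12 | all-trans 1,1'-[3-(azidomethyl)-4-(hydroxymethyl)cyclobutane-1,2-diyl]di(ethan-1-one) | CC(=O)[C@H]1[C@H](CN=[N+]=[N-])[C@@H](CO)[C@@H]1C(C)=O
F3 | step 12 | all-trans [3,4-diacetyl-2-(azidomethyl)cyclobutyl]methyl methanesulfonate | CC(=O)[C@H]1[C@H](CN=[N+]=[N-])[C@@H](COS(C)(=O)=O)[C@@H]1C(C)=O
F4 | step 12 | di-tert-butyl N-{[all-trans-3,4-diacetyl-2-(azidomethyl)cyclobutyl]methyl}imidodicarbonate | CC(=O)[C@H]1[C@H](CN=[N+]=[N-])[C@@H](CN(C(=O)OC(C)(C)C)C(=O)OC(C)(C)C)[C@@H]1C(C)=O
F5 | step 8 | all-trans 1-{2,3-bis[(benzyloxy)methyl]-4-(1-nitroethyl)cyclobutyl}ethan-1-one (mixture at the nitro-bearing carbon) | CC(=O)[C@H]1[C@H](COCc2ccccc2)[C@@H](COCc2ccccc2)[C@@H]1C(C)[N+](=O)[O-]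
F6 | step 7 | (3S,4R)-3,4-bis[(benzyloxy)methyl]-1-(1-ethoxyvinyl)cyclobut-1-ene | CCOC(=C)C1=C[C@H](COCc2ccccc2)[C@H]1COCc1ccccc1
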